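**Strategy**

Everything rests on cutting both aryl C–O bonds of the catechol: the ring oxygens are introduced last, onto an arene that already holds both bromines and the sulfone side chain. With the benzene ring numbered C1 (CH2SO2CH3), C2 (H), C3 and C4 (OH), C5 and C6 (Br), the hydroxyls sit meta and ortho to the C5 bromine, which is where toluene dioxygenase habitually places its two oxygens on a halobenzene. In a single operation the enzyme adds O2 across the C3–C4 edge of 1,2-dibromo-3-(methylsulfonylmethyl)benzene, giving a cis-dihydrodiol with both C–Br bonds intact; a dehydrogenase then restores aromaticity. The precursor has no ring oxygen and is reached in two steps from 2,3-dibromotoluene.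

Key step: step 3

Remark: sulfur is brought to the sulfone level before the enzymatic step, because a sulfide would be sulfoxidised by the dioxygenase and neither the dihydrodiol nor the catechol would survive NBS.
Remark: diol 5 is written as the cis-(1S,2S) isomer, the absolute sense in which this enzyme oxidises bromobenzene; the assignment has no bearing on the achiral target.
Assumption: the dehydrogenase of step 4 is taken to remove hydride from the carbinol carbon next to C–Br, so intermediate 6 is drawn as that ketone; hydride loss at the other carbinol would converge on the same catechol.

**Route**

Step 1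
Reactants: 1 2,3-dibromotoluene (1,2-dibromo-3-methylbenzene)
Product: 2 2,3-dibromobenzyl bromide (1,2-dibromo-3-(bromomethyl)benzene)
Conditions: NBS (1.05 equiv), AIBN (5 mol %), PhCF3, 85 °C
Reagents that add atoms: N-bromosuccinimide, O=C1CCC(=O)N1Br
Why: Wohl–Ziegler radical-chain bromination should take the only benzylic C–H position, since the two ring bromines deactivate the arene toward electrophilic substitution and the aryl C–Br bonds do not enter the bromine-atom chain.

Step 2
Reactants: 2 2,3-dibromobenzyl bromide; 3 sodium methanesulfinate
Product: 4 1,2-dibromo-3-(methylsulfonylmethyl)benzene
Conditions: MeSO2Na (1.3 equiv), DMF, 60 °C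
Reagents that add atoms: sodium methanesulfinate (compound 3), CS(=O)[O-].[Na+]
Why: SN2 alkylation of the ambident sulfinate at sulfur by the primary benzylic bromide should give the sulfone directly at its final oxidation level, while the aryl bromides are inert to this nucleophile without a metal catalyst.

Step 3
Reactants: 4 1,2-dibromo-3-(methylsulfonylmethyl)benzene
Product: 5 (1S,2S)-3,4-dibromo-5-(methylsulfonylmethyl)cyclohexa-3,5-diene-1,2-diol
Conditions: E. coli JM109(pDTG601A) whole cells (toluene dioxygenase TodC1C2BA, IPTG-induced), air, glucose feed, KH2PO4/K2HPO4-buffered medium pH 7.2, 30 °C; 4 dosed in DMSO; EtOAc extraction at pH 8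
Reagents that add atoms: dioxygen, O=O
Why: Non-haem iron arene cis-dihydroxylation: electrons from NADH travel through the reductase, the ferredoxin and the [2Fe-2S] centre of the oxygenase to a mononuclear iron site, where O2 is bound side-on and activated as a (hydro)peroxo complex of trivalent iron that transfers both of its oxygen atoms to the adjacent carbons C3 and C4 from one face of the ring, so the two new C–O bonds are necessarily cis. The closest known reactions are the toluene dioxygenase oxidations of bromobenzene and of ortho-dihalobenzenes, which give cis-dihydrodiols oxygenated ortho and meta to a halogen with the carbon–halogen bonds retained. No ring is closed; the benzene ring simply becomes a cyclohexa-3,5-diene. The two new stereocentres (C3 and C4 of the arene, C1 and C2 of diol 5) are controlled by the enzyme pocket, which fixes the face that the ring presents to iron; the (1S,2S) sense is expected by analogy with the halobenzene diols, and either enantiomer would serve because step 4 flattens both centres. The selectivity that matters is the choice of the C3–C4 edge over the only other unsubstituted edge, C2–C3: the lipophilic C5 bromine should lodge in the hydrophobic pocket that normally holds the methyl group of toluene, which places C4 and C3 above the iron, while the polar CH2SO2CH3 arm at C1 is pushed toward the solvent channel and keeps C2 away from the metal. The sulfone is already fully oxidised, so sulfoxidation cannot compete, and the electron-poor benzylic CH2 should resist the monooxygenation that this enzyme performs on ordinary benzylic positions.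

Step 4
Reactants: 5 (1S,2S)-3,4-dibromo-5-(methylsulfonylmethyl)cyclohexa-3,5-diene-1,2-diol
Product: 7 3,4-dibromo-5-(methylsulfonylmethyl)benzene-1,2-diol (target), via alpha-hydroxy dienone 6 (not isolated)
Conditions: resting E. coli cells expressing cis-dihydrodiol dehydrogenase TodD [JM109(pDTG602)], air, KH2PO4/K2HPO4 buffer pH 7.0, 30 °C; then pH 3, EtOAc
Reagents that add atoms: none
Why: NAD+-dependent alcohol dehydrogenation, the natural second reaction of the toluene catabolic pathway, should take a hydride from one carbinol carbon to give ketol 6, whose enolisation to the aromatic catechol is irreversible, while respiration of the cells reoxidises NADH with O2 (ending as water) and the neutral aqueous medium leaves the C–Br bonds and the sulfone untouched; both stereocentres of 5 disappear here.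

**Compound list**

1 | 2,3-dibromotoluene (1,2-dibromo-3-methylbenzene) | Cc1cccc(Br)c1Br | starting material
2 | 2,3-dibromobenzyl bromide (1,2-dibromo-3-(bromomethyl)benzene) | BrCc1cccc(Br)c1Br | intermediate
3 | sodium methanesulfinate | CS(=O)[O-].[Na+] | starting material
4 | 1,2-dibromo-3-(methylsulfonylmethyl)benzene | CS(=O)(=O)Cc1cccc(Br)c1Br | intermediate
5 | (1S,2S)-3,4-dibromo-5-(methylsulfonylmethyl)cyclohexa-3,5-diene-1,2-diol (cis-diol) | CS(=O)(=O)CC1=C[C@H](O)[C@H](O)C(Br)=C1Br | intermediate
6 | (6S)-2,3-dibromo-6-hydroxy-4-(methylsulfonylmethyl)cyclohexa-2,4-dien-1-one | CS(=O)(=O)CC1=C[C@H](O)C(=O)C(Br)=C1Br | intermediate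
7 | 3,4-dibromo-5-(methylsulfonylmethyl)benzene-1,2-diol | CS(=O)(=O)Cc1cc(O)c(O)c(Br)c1Br | target

**Step count and risks**

Total step count: 4. Longest linear sequence: 4 steps (1 → 2 → 4 → 5 → 7).

Steps most likely to fail:

1. Step 3 (key step). The enzyme may not turn over a 1,2,3-trisubstituted, polar substrate, or oxygen may be delivered to the C2–C3 edge or to the benzylic carbon instead of C3–C4. The fallback gives up late-stage oxygenation for an oxygen-first, bromine-second sequence of classical aromatic chemistry. It sets out from sodium methanesulfinate 3, used together with purchased vanillin F1, and rejoins the route at target 7. Vanillin F1 should be dibrominated (Br2, Fe powder cat., AcOH) ortho to the phenol and para to the methoxy group to give 5,6-dibromovanillin F2. BBr3 in CH2Cl2 should then cleave the methyl ether to 2,3-dibromo-4,5-dihydroxybenzaldehyde F3, and NaBH4 in MeOH should reduce the aldehyde to 2,3-dibromo-4,5-dihydroxybenzyl alcohol F4. Warming F4 with 3 in aqueous AcOH should give 7 by attack of the sulfinate sulfur on the para-quinone methide that this para-hydroxybenzyl alcohol forms on loss of water.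

2. Step 4. The dehydrogenase may reject the tetrasubstituted diol, the diol may dehydrate to phenols before it is oxidised, or the catechol may be degraded oxidatively in the aerated cell suspension. The fallback replaces the enzyme by chemical hydride abstraction; it sets out from diol 5 and returns at 7. DDQ (2.2 equiv, dioxane, 10 °C) should oxidise 5 through 6 and 7 to the ortho-quinone 3,4-dibromo-5-(methylsulfonylmethyl)cyclohexa-3,5-diene-1,2-dione F5. This is not isolated but reduced at once in the same flask with aqueous Na2S2O4 to 7. Oxidation of a dihydrodiol to the quinone followed by reduction to the catechol is established for arene dihydrodiols, and the immediate reduction limits tautomerisation of F5 to a quinone methide.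

3. Step 1. The radical bromination may not stop cleanly at the monobromide, leaving mixtures of unreacted 1, 2 and over-brominated material that are hard to separate. The fallback obtains selectivity by overshooting and correcting; it sets out from 1 and returns at 2. Excess NBS (2.4 equiv, AIBN, PhCF3, reflux) should consume all of 1 and push the material toward 1,2-dibromo-3-(dibromomethyl)benzene F6. Treatment with (EtO)2P(O)H and iPr2NEt in THF at 0 °C should then remove one benzylic bromine from F6 selectively, leaving any 2 already present untouched.

**Further compounds**

F1 | step 3 | vanillin (4-hydroxy-3-methoxybenzaldehyde, purchased) | COc1cc(C=O)ccc1O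
F2 | step 3 | 5,6-dibromovanillin (2,3-dibromo-4-hydroxy-5-methoxybenzaldehyde) | COc1cc(C=O)c(Br)c(Br)c1O
F3 | step 3 | 2,3-dibromo-4,5-dihydroxybenzaldehyde | O=Cc1cc(O)c(O)c(Br)c1Br
F4 | step 3 | 2,3-dibromo-4,5-dihydroxybenzyl alcohol | OCc1cc(O)c(O)c(Br)c1Br
F5 | step 4 | 3,4-dibromo-5-(methylsulfonylmethyl)cyclohexa-3,5-diene-1,2-dione | CS(=O)(=O)CC1=CC(=O)C(=O)C(Br)=C1Br
F6 | step 1 | 1,2-dibromo-3-(dibromomethyl)benzene | BrC(Br)c1cccc(Br)c1Br
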